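**Plan**
Numbering for rings B/D follows the 2H-chromene: O1, C2(Me2), C3=C4, C4a, C5 (isoflavonyl), C6, C7 (OMe), C8 (OH), C8a; rings A/C are the chromone.
Retrosynthesis: cut first the aryl ether bond C8a–O1 of ring D, then the bond from C5 of ring B to C3 of the chromone, then the side-chain C3=C4 bond and the two C2–methyl bonds.
Enabling feature: the free C8 hydroxyl of ring B lies ortho to C8a, so two-electron oxidation of this phenol makes C8a electrophilic. The cis C3=C4 alkene on the neighbouring C4a holds the tertiary hydroxyl oxygen O1 within reach, so ring D can close by C–H to C–O exchange with no halogen or directing group at C8a.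
Forward: rings A/C are made as a 3-iodochromone from 2,4-dihydroxyacetophenone. Ring B comes from 6-bromoisovanillin, whose CHO becomes the cis-alkenyl carbinol and whose Br becomes a boronate. Suzuki union, global desilylation, then ring D is closed last.
Stereochemistry: there is no stereocentre; the only element is the Z geometry of C3=C4, set by the Still–Gennari olefination and then fixed inside ring D.

Key step: step 10

Remark on the chemistry: the target is achiral, and 2-bromo-5-hydroxy-4-methoxybenzaldehyde (6-bromoisovanillin) is assumed to be commercially available.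

**Route**

Step 1
Reactants: 1 2,4-dihydroxyacetophenone
Product: 2 1-{2-hydroxy-4-[(triisopropylsilyl)oxy]phenyl}ethan-1-one
Conditions: TIPSCl, imidazole, CH2Cl2, 0 °C to rt
Reagents that add atoms: triisopropylsilyl chloride (TIPSCl), CC(C)[Si](Cl)(C(C)C)C(C)C
Why: The 2-hydroxyl is held in a hydrogen bond to the acetyl carbonyl, so silyl ether formation should take place only at the more acidic, unhindered 4-hydroxyl.

Step 2
Reactants: 2 1-{2-hydroxy-4-[(triisopropylsilyl)oxy]phenyl}ethan-1-one
Product: 3 (E)-3-(dimethylamino)-1-{2-hydroxy-4-[(triisopropylsilyl)oxy]phenyl}prop-2-en-1-one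
Conditions: Me2NCH(OMe)2, toluene, 90 °C
Reagents that add atoms: N,N-dimethylformamide dimethyl acetal, COC(OC)N(C)C
Why: Condensation of the methyl ketone with the amide acetal (enaminone formation) is the standard first stage of chromone synthesis from 2-hydroxyacetophenones and leaves the chelated phenol untouched.

Step 3
Reactants: 3 (E)-3-(dimethylamino)-1-{2-hydroxy-4-[(triisopropylsilyl)oxy]phenyl}prop-2-en-1-one
Product: 4 3-iodo-7-[(triisopropylsilyl)oxy]-4H-chromen-4-one
Conditions: I2, pyridine, CHCl3, rt
Reagents that add atoms: iodine (I2), II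
Why: Iodination of the enaminone α-carbon, ring closure of the phenol onto the resulting iminium carbon and loss of dimethylamine (enaminone iodocyclisation) should give the 3-iodochromone, with the amine base buffering the acid so that the silyl ether survives.

Step 4
Reactants: 5 2-bromo-5-hydroxy-4-methoxybenzaldehyde (6-bromoisovanillin)
Product: 6 2-bromo-4-methoxy-5-[(triisopropylsilyl)oxy]benzaldehyde
Conditions: TIPSCl, imidazole, DMF, rt
Reagents that add atoms: triisopropylsilyl chloride (TIPSCl), CC(C)[Si](Cl)(C(C)C)C(C)C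
Why: Standard silylation masks the only hydroxyl against the strong bases of steps 5 and 6 with a group that fluoride later removes without acid.

Step 5
Reactants: 6 2-bromo-4-methoxy-5-[(triisopropylsilyl)oxy]benzaldehyde
Product: 7 methyl (Z)-3-{2-bromo-4-methoxy-5-[(triisopropylsilyl)oxy]phenyl}prop-2-enoate
Conditions: (CF3CH2O)2P(O)CH2CO2Me, KN(SiMe3)2, 18-crown-6, THF, −78 °C
Reagents that add atoms: methyl bis(2,2,2-trifluoroethyl)phosphonoacetate, COC(=O)CP(=O)(OCC(F)(F)F)OCC(F)(F)F
Why: In the Still–Gennari variant of the Horner–Wadsworth–Emmons reaction the electron-poor trifluoroethyl phosphonate eliminates fast from the kinetically formed adduct, so an aromatic aldehyde should give mainly the Z enoate, which becomes the cis C3=C4 bond.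

Step 6
Reactants: 7 methyl (Z)-3-{2-bromo-4-methoxy-5-[(triisopropylsilyl)oxy]phenyl}prop-2-enoate
Product: 8 (Z)-4-{2-bromo-4-methoxy-5-[(triisopropylsilyl)oxy]phenyl}-2-methylbut-3-en-2-ol
Conditions: MeMgBr (3 equiv), THF, −40 to 0 °C; aqueous work-up
Reagents that add atoms: methylmagnesium bromide (two methyl groups), C[Mg]Br
Why: Double 1,2-addition of the Grignard reagent to the ester, through the methyl ketone, should give the tertiary carbinol without touching the alkene geometry, the aryl bromide or the silyl ether.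

Step 7
Reactants: 8 (Z)-4-{2-bromo-4-methoxy-5-[(triisopropylsilyl)oxy]phenyl}-2-methylbut-3-en-2-ol
Product: 9 (Z)-4-{4-methoxy-2-(4,4,5,5-tetramethyl-1,3,2-dioxaborolan-2-yl)-5-[(triisopropylsilyl)oxy]phenyl}-2-methylbut-3-en-2-ol
Conditions: B2pin2, Pd(dppf)Cl2 (cat.), KOAc, 1,4-dioxane, 85 °C
Reagents that add atoms: bis(pinacolato)diboron (B2pin2), CC1(C)OB(OC1(C)C)B1OC(C)(C)C(C)(C)O1
Why: Miyaura borylation with the weak base KOAc converts the aryl bromide into the pinacol boronate while the tertiary alcohol stays un-ionised and so should not engage the arylpalladium intermediate.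

Step 8
Reactants: 9 (Z)-4-{4-methoxy-2-(4,4,5,5-tetramethyl-1,3,2-dioxaborolan-2-yl)-5-[(triisopropylsilyl)oxy]phenyl}-2-methylbut-3-en-2-ol; 4 3-iodo-7-[(triisopropylsilyl)oxy]-4H-chromen-4-one
Product: 10 3-{2-[(Z)-3-hydroxy-3-methylbut-1-en-1-yl]-5-methoxy-4-[(triisopropylsilyl)oxy]phenyl}-7-[(triisopropylsilyl)oxy]-4H-chromen-4-one
Conditions: Pd(OAc)2 (cat.), SPhos, K2CO3, 1,4-dioxane/H2O, 70 °C
Reagents that add atoms: none
Why: Suzuki–Miyaura coupling of 3-iodochromones with arylboron reagents is the standard isoflavone assembly, and the bulky electron-rich SPhos ligand should carry the ortho-substituted boronate through transmetalation; any early loss of the ring A silyl group would be harmless because step 9 removes both.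

Step 9
Reactants: 10 3-{2-[(Z)-3-hydroxy-3-methylbut-1-en-1-yl]-5-methoxy-4-[(triisopropylsilyl)oxy]phenyl}-7-[(triisopropylsilyl)oxy]-4H-chromen-4-one
Product: 11 7-hydroxy-3-{4-hydroxy-2-[(Z)-3-hydroxy-3-methylbut-1-en-1-yl]-5-methoxyphenyl}-4H-chromen-4-one
Conditions: Bu4NF, AcOH, THF, 0 °C to rt
Reagents that add atoms: none
Why: Buffered fluoride cleaves both phenolic silyl ethers (desilylation) under conditions that should spare the acid-labile cis tertiary allylic alcohol and the base-sensitive pyranone ring.

Step 10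
Reactants: 11 7-hydroxy-3-{4-hydroxy-2-[(Z)-3-hydroxy-3-methylbut-1-en-1-yl]-5-methoxyphenyl}-4H-chromen-4-one
Product: 14 7-hydroxy-3-(8-hydroxy-7-methoxy-2,2-dimethyl-2H-chromen-5-yl)-4H-chromen-4-one (target), via aryloxyiodane 12 (not isolated), via dienone 13 (not isolated)
Conditions: PhI(OAc)2 (1.0 equiv, slow addition), (CF3)2CHOH/CH2Cl2 (1:4), −40 to 0 °C
Reagents that add atoms: none
Why: Proposed new method: the electron-rich ring B phenol (C8–OH) should exchange for an acetate on the trivalent iodine of PhI(OAc)2 to give aryloxyiodane 12, whose O–I bond breaks heterolytically with loss of iodobenzene (a two-electron oxidation of the phenol) as the tertiary hydroxyl oxygen O1 bonds to C8a, the free carbon ortho to the oxidised oxygen, giving dienone 13, which enolises at once to the aromatic chromene 14. The closest known reaction type is the hypervalent iodine mediated dehydrogenative cyclisation of aryl-tethered alcohols onto C–H positions of electron-rich arenes to give chromans, together with iodane-mediated phenol dearomatisation by tethered oxygen nucleophiles; what has not been shown is capture at an unsubstituted ortho carbon of a free phenol by a tertiary allylic alcohol with rearomatisation to a 2H-chromene. Ring D closes in the 6-endo-trig mode with respect to the C4a=C8a bond of the oxidised ring (ring atoms O1, C2, C3, C4, C4a, C8a), which the cis C3=C4 alkene on C4a makes geometrically easy. No stereocentre is created (C8a of 13 is only transiently tetrahedral), and the Z alkene, being attached meta to the oxidised oxygen and so not conjugated with the electrophilic positions C5, C7 and C8a, should keep its geometry. The step needs ring B and not ring A to be oxidised, which the substrate secures because the ring A hydroxyl is a vinylogous acid conjugated with the C4 carbonyl and far harder to oxidise than the methoxy-substituted ring B phenol. It also needs O1 to add at C8a and not ipso at C5 or C7: the isoflavonyl group on C5 pushes the CMe2OH terminus to the C8a side, ipso attack would build a fully substituted carbon next to a tertiary ether, and only the C8a adduct can aromatise irreversibly, whereas a C5 or C7 adduct is a quinol ether or ketal that can revert in the acidic fluoroalcohol medium.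

**Compound list**
1 | 2,4-dihydroxyacetophenone | CC(=O)c1ccc(O)cc1O | starting material
2 | 1-{2-hydroxy-4-[(triisopropylsilyl)oxy]phenyl}ethan-1-one | CC(=O)c1ccc(O[Si](C(C)C)(C(C)C)C(C)C)cc1O | intermediate
3 | (E)-3-(dimethylamino)-1-{2-hydroxy-4-[(triisopropylsilyl)oxy]phenyl}prop-2-en-1-one | CN(C)/C=C/C(=O)c1ccc(O[Si](C(C)C)(C(C)C)C(C)C)cc1O | intermediate
4 | 3-iodo-7-[(triisopropylsilyl)oxy]-4H-chromen-4-one | O=c1c(I)coc2cc(O[Si](C(C)C)(C(C)C)C(C)C)ccc12 | intermediate
5 | 2-bromo-5-hydroxy-4-methoxybenzaldehyde (6-bromoisovanillin) | COc1cc(Br)c(C=O)cc1O | starting material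
6 | 2-bromo-4-methoxy-5-[(triisopropylsilyl)oxy]benzaldehyde | COc1cc(Br)c(C=O)cc1O[Si](C(C)C)(C(C)C)C(C)C | intermediate
7 | methyl (Z)-3-{2-bromo-4-methoxy-5-[(triisopropylsilyl)oxy]phenyl}prop-2-enoate | COC(=O)/C=C\c1cc(O[Si](C(C)C)(C(C)C)C(C)C)c(OC)cc1Br | intermediate
8 | (Z)-4-{2-bromo-4-methoxy-5-[(triisopropylsilyl)oxy]phenyl}-2-methylbut-3-en-2-ol | CC(C)(O)/C=C\c1cc(O[Si](C(C)C)(C(C)C)C(C)C)c(OC)cc1Br | intermediate
9 | (Z)-4-{4-methoxy-2-(4,4,5,5-tetramethyl-1,3,2-dioxaborolan-2-yl)-5-[(triisopropylsilyl)oxy]phenyl}-2-methylbut-3-en-2-ol | CC(C)(O)/C=C\c1cc(O[Si](C(C)C)(C(C)C)C(C)C)c(OC)cc1B1OC(C)(C)C(C)(C)O1 | intermediate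
10 | 3-{2-[(Z)-3-hydroxy-3-methylbut-1-en-1-yl]-5-methoxy-4-[(triisopropylsilyl)oxy]phenyl}-7-[(triisopropylsilyl)oxy]-4H-chromen-4-one | CC(C)(O)/C=C\c1cc(O[Si](C(C)C)(C(C)C)C(C)C)c(OC)cc1-c1coc2cc(O[Si](C(C)C)(C(C)C)C(C)C)ccc2c1=O | intermediate
11 | 7-hydroxy-3-{4-hydroxy-2-[(Z)-3-hydroxy-3-methylbut-1-en-1-yl]-5-methoxyphenyl}-4H-chromen-4-one | CC(C)(O)/C=C\c1cc(O)c(OC)cc1-c1coc2cc(O)ccc2c1=O | intermediate
12 | acetoxy(phenyl)-λ3-iodanyl ether of the ring B phenol of 11 (aryloxyiodane, formed in the flask) | CC(=O)OI(Oc1cc(/C=C\C(C)(C)O)c(-c2coc3cc(O)ccc3c2=O)cc1OC)c1ccccc1 | intermediate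
13 | 7-hydroxy-3-(7-methoxy-2,2-dimethyl-8-oxo-8,8a-dihydro-2H-chromen-5-yl)-4H-chromen-4-one (dienone, racemic at C8a, formed in the flask) | COC1=CC(-c2coc3cc(O)ccc3c2=O)=C2C=CC(C)(C)OC2C1=O | intermediate
14 | 7-hydroxy-3-(8-hydroxy-7-methoxy-2,2-dimethyl-2H-chromen-5-yl)-4H-chromen-4-one | COc1cc(-c2coc3cc(O)ccc3c2=O)c2c(c1O)OC(C)(C)C=C2 | target

**Step count and risks**
Total steps: 10. Longest linear sequence: 7 steps (steps 4 to 10, from 5).

Steps most likely to fail:

1. Step 10 (Proposed new method). The oxidised ring may be captured at the wrong carbon (ipso at C5, or at C7 by acetate or solvent) to give quinol ethers that cannot aromatise. The product phenol, which is more electron-rich than 11, may be oxidised further. The allylic alcohol may ionise in the fluoroalcohol medium.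
 Fallback with known chemistry, replacing the C–H oxidation by a halide-based aryl ether coupling; it sets out from 11 and comes back at 14. Amine-catalysed ortho-bromination of the ring B phenol (NBS, cat. i-Pr2NH, CH2Cl2, −78 °C) at its only free ortho position should give 3-{3-bromo-4-hydroxy-2-[(Z)-3-hydroxy-3-methylbut-1-en-1-yl]-5-methoxyphenyl}-7-hydroxy-4H-chromen-4-one F1. Silylation of both phenols (TBSCl, imidazole, DMF) gives the bis(tert-butyldimethylsilyl) ether F2. Intramolecular palladium-catalysed etherification of the aryl bromide by the tertiary alcohol (Pd(OAc)2, 2-(di-tert-butylphosphino)-1,1'-binaphthyl, Cs2CO3, toluene, 80 °C; Buchwald–Hartwig C–O coupling) closes ring D to give 7-[(tert-butyldimethylsilyl)oxy]-3-{8-[(tert-butyldimethylsilyl)oxy]-7-methoxy-2,2-dimethyl-2H-chromen-5-yl}-4H-chromen-4-one F3. Bu4NF/AcOH in THF then gives 14.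

2. Step 5. Z selectivity may be insufficient with the ortho-brominated, electron-rich aldehyde, or the geometry may erode before or during step 6.
 Fallback that sets the cis geometry by alkyne semihydrogenation; it sets out from 6 and comes back at 8, bypassing steps 5 and 6. Ohira–Bestmann homologation (dimethyl (1-diazo-2-oxopropyl)phosphonate, K2CO3, MeOH) gives (4-bromo-5-ethynyl-2-methoxyphenoxy)triisopropylsilane F4. Deprotonation with EtMgBr in THF and addition to acetone gives 4-{2-bromo-4-methoxy-5-[(triisopropylsilyl)oxy]phenyl}-2-methylbut-3-yn-2-ol F5. Semihydrogenation (H2, Pd/CaCO3 poisoned with Pb(OAc)2, quinoline, EtOAc) should give the Z alkene 8.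

3. Step 8. Transmetalation of the hindered ortho-substituted boronate may be slow, with competing protodeboronation and base-induced opening or deiodination of the iodochromone.
 Fallback with reversed coupling roles and no boron or aqueous base; it sets out from 4 and 8 and comes back at 10, bypassing step 7. Zinc insertion into the C–I bond of 4 (Zn dust, LiCl, THF) gives {4-oxo-7-[(triisopropylsilyl)oxy]-4H-chromen-3-yl}zinc iodide F6. Negishi coupling of F6 with aryl bromide 8 (Pd(OAc)2, SPhos, THF, 25 to 50 °C), a coupling type that tolerates a free alcohol, should give 10.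

**Further compounds**
F1 | step 10 | 3-{3-bromo-4-hydroxy-2-[(Z)-3-hydroxy-3-methylbut-1-en-1-yl]-5-methoxyphenyl}-7-hydroxy-4H-chromen-4-one | CC(C)(O)/C=C\c1c(Br)c(O)c(OC)cc1-c1coc2cc(O)ccc2c1=O
F2 | step 10 | 3-{3-bromo-4-[(tert-butyldimethylsilyl)oxy]-2-[(Z)-3-hydroxy-3-methylbut-1-en-1-yl]-5-methoxyphenyl}-7-[(tert-butyldimethylsilyl)oxy]-4H-chromen-4-one | CC(C)(O)/C=C\c1c(Br)c(O[Si](C)(C)C(C)(C)C)c(OC)cc1-c1coc2cc(O[Si](C)(C)C(C)(C)C)ccc2c1=O
F3 | step 10 | 7-[(tert-butyldimethylsilyl)oxy]-3-{8-[(tert-butyldimethylsilyl)oxy]-7-methoxy-2,2-dimethyl-2H-chromen-5-yl}-4H-chromen-4-one | COc1cc(-c2coc3cc(O[Si](C)(C)C(C)(C)C)ccc3c2=O)c2c(c1O[Si](C)(C)C(C)(C)C)OC(C)(C)C=C2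
F4 | step 5 | (4-bromo-5-ethynyl-2-methoxyphenoxy)triisopropylsilane | C#Cc1cc(O[Si](C(C)C)(C(C)C)C(C)C)c(OC)cc1Br
F5 | step 5 | 4-{2-bromo-4-methoxy-5-[(triisopropylsilyl)oxy]phenyl}-2-methylbut-3-yn-2-ol | CC(C)(O)C#Cc1cc(O[Si](C(C)C)(C(C)C)C(C)C)c(OC)cc1Br
F6 | step 8 | {4-oxo-7-[(triisopropylsilyl)oxy]-4H-chromen-3-yl}zinc iodide | O=c1c([Zn]I)coc2cc(O[Si](C(C)C)(C(C)C)C(C)C)ccc12
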